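The cyclohexene ring of the target (C1 = ring CH carrying the C1′H2O–coumarin arm, C2(Me)=C3, C4H2, C5 = CHOAc, C6 = CMe2) is opened at C1–C6 and C4–C5. The key step exploits the C2=C3 ring alkene as the retron of a [4+2] addition whose two-carbon partner brings oxygen-bearing C5 and gem-dimethyl C6. Its precursors are a (Z)-2-silyloxydiene carrying the PMB-protected C1′ arm on the enol terminus and 2-methyl-1-nitropropene. One operation should give the ring, the quaternary C6, the C1 stereocentre, a regiodefined C2=C3 enol silane (later C2–Me) and a C5 nitro group (later ketone, then trans acetate).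

Key step: step 6

Remark: the target is (1R,5R) in the ring numbering above, with the C5 acetate trans to the C1 side chain; the enol silane is triethylsilyl so that MeLi can release the C2 enolate in step 7, and the catalyst antipode in step 6 that gives (R) at C1 is assumed to be found by a first screen.

Step 1
Reactants: 1 propane-1,3-diol
Product: 3 3-[(4-methoxybenzyl)oxy]propan-1-ol, via sodium 3-hydroxypropan-1-olate 2 (not isolated)
Conditions: NaH (1.0 equiv), 1 (4 equiv), THF, 0 °C; then 4-methoxybenzyl chloride (1.0 equiv), Bu4NI (5 mol %), 0 °C → rt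
Reagents that add atoms: 4-methoxybenzyl chloride, COc1ccc(CCl)cc1
Why: Williamson ether synthesis, in which the excess of the symmetrical diol should keep double alkylation low and is washed out with water.

Step 2
Reactants: 3 3-[(4-methoxybenzyl)oxy]propan-1-ol
Product: 4 3-[(4-methoxybenzyl)oxy]propanal
Conditions: 2,2,6,6-tetramethylpiperidin-1-oxyl (TEMPO, 10 mol %), PhI(OAc)2 (1.1 equiv), CH2Cl2, rt
Reagents that add atoms: none
Why: oxoammonium (TEMPO/PhI(OAc)2) oxidation stops at the aldehyde and needs no base, so the β-alkoxy aldehyde is not exposed to elimination.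

Step 3
Reactants: 4 3-[(4-methoxybenzyl)oxy]propanal; 5 vinylmagnesium bromide
Product: 6 5-[(4-methoxybenzyl)oxy]pent-1-en-3-ol (racemic)
Conditions: 5 (1.2 equiv), THF, −78 → 0 °C; aq NH4Cl
Reagents that add atoms: none
Why: Grignard 1,2-addition to the aldehyde; the new carbinol centre is racemic and is removed in the next step.

Step 4
Reactants: 6 5-[(4-methoxybenzyl)oxy]pent-1-en-3-ol
Product: 7 5-[(4-methoxybenzyl)oxy]pent-1-en-3-one
Conditions: Dess–Martin periodinane (1.2 equiv), CH2Cl2, 0 °C → rt; used at once
Reagents that add atoms: none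
Why: Dess–Martin oxidation of the allylic alcohol to the vinyl ketone under mild, nearly neutral conditions that spare the PMB ether and the polymerisable enone.

Step 5
Reactants: 7 5-[(4-methoxybenzyl)oxy]pent-1-en-3-one
Product: 8 (Z)-3-(triethylsilyloxy)-5-(4-methoxybenzyloxy)penta-1,3-diene
Conditions: Et3SiOTf (1.2 equiv), Et3N (2.0 equiv), CH2Cl2, −78 → 0 °C
Reagents that add atoms: triethylsilyl trifluoromethanesulfonate, CC[Si](CC)(CC)OS(=O)(=O)C(F)(F)F
Why: soft enolisation with a silyl triflate and a tertiary amine; the ketone has a single enolisable CH2, and the (Z)-enol silane, with CH2OPMB anti to the vinyl group, is the usual product and the geometry that can reach the s-cis conformation.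

Step 6
Reactants: 8 (Z)-3-(triethylsilyloxy)-5-(4-methoxybenzyloxy)penta-1,3-diene; 9 2-methyl-1-nitroprop-1-ene
Product: 10 triethyl{[(4S,6R)-6-{[(4-methoxybenzyl)oxy]methyl}-5,5-dimethyl-4-nitrocyclohex-1-en-1-yl]oxy}silane (nitro cis to CH2OPMB)
Conditions: N-benzhydryl-2-{3-[3,5-bis(trifluoromethyl)phenyl]thioureido}-N,3,3-trimethylbutanamide (20 mol %, enantiomer chosen for the required C1 configuration), 9 (3 equiv), 4 Å MS, toluene (1 M), −20 °C → rt; chromatography on Et3N-deactivated silica
Reagents that add atoms: none
Why: Proposed new method: the two thiourea N–H bonds bind the nitro group of 9 and lower its LUMO, so that the enol-silane terminus of 8 (future C1) attacks the β-carbon (future C6) and the developing nitronate carbon (C5) bonds to the vinyl terminus (C4), as a strongly asynchronous [4+2] cycloaddition or, in the limit, a double Michael sequence. The closest known reaction type is the thermal Diels–Alder reaction of 2-silyloxydienes with nitroalkenes, together with hydrogen-bond-donor catalysis of additions to nitroalkenes; a catalytic enantioselective version with a β,β-disubstituted nitroalkene is not established. The cyclohexene ring is closed by suprafacial [4+2] union of the four diene carbons with the two alkene carbons (a 6-endo-trig Michael closure of the nitronate in the stepwise limit). C1 is set by the catalyst, which must distinguish the two faces of the enol silane as the C1–C6 bond forms, and C5 by an endo nitro group, which ends up cis to the outside CH2OPMB group and is erased later. The step needs regioselectivity, which the silyloxy donor secures by placing the largest HOMO coefficient on the substituted enol carbon, while the (Z)-geometry keeps CH2OPMB outside the s-cis diene. Enantioselectivity at C1 is the insecure point, and step 10 should remove any minor enantiomer as a diastereomer.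

Step 7
Reactants: 10 triethyl{[(4S,6R)-6-{[(4-methoxybenzyl)oxy]methyl}-5,5-dimethyl-4-nitrocyclohex-1-en-1-yl]oxy}silane
Product: 13 (6R)-6-{[(4-methoxybenzyl)oxy]methyl}-5,5-dimethyl-4-nitrocyclohex-1-en-1-yl trifluoromethanesulfonate (either or both C4 epimers), via enol silane lithium nitronate 11 (not isolated), via dilithium nitronate enolate 12 (not isolated)
Conditions: MeLi (2.1 equiv), THF, −78 → 0 °C; PhNTf2 (1.05 equiv), −78 → 0 °C; AcOH, −78 °C
Reagents that add atoms: N-phenylbis(trifluoromethanesulfonimide), FC(F)(F)S(=O)(=O)N(c1ccccc1)S(=O)(=O)C(F)(F)F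
Why: regiospecific enolate generation from the enol silane followed by O-triflation: the first MeLi turns the acidic nitro group into its inert lithium nitronate, the second cleaves the Si–O bond with no amine present, so the C2=C3 enolate cannot equilibrate, and PhNTf2 should sulfonylate this hard, far more basic oxygen in preference to the delocalised nitronate, which acetic acid then returns to the nitro group (the C5 configuration is of no consequence).

Step 8
Reactants: 13 (6R)-6-{[(4-methoxybenzyl)oxy]methyl}-5,5-dimethyl-4-nitrocyclohex-1-en-1-yl trifluoromethanesulfonate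
Product: 14 1-methoxy-4-({[(1R)-2,6,6-trimethyl-5-nitrocyclohex-2-en-1-yl]methoxy}methyl)benzene (either or both C5 epimers)
Conditions: SnMe4 (3 equiv), Pd(PPh3)4 (5 mol %), LiCl (3 equiv), DMF, 70 °C
Reagents that add atoms: tetramethyltin, C[Sn](C)(C)C
Why: Stille coupling of an enol triflate: oxidative addition of zerovalent palladium into the C2–O bond, LiCl-assisted transmetallation and reductive elimination should place the methyl group on C2 with the alkene fixed at C2=C3, under neutral conditions that leave the secondary nitro group and C1 untouched.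

Step 9
Reactants: 14 1-methoxy-4-({[(1R)-2,6,6-trimethyl-5-nitrocyclohex-2-en-1-yl]methoxy}methyl)benzene
Product: 16 (5R)-5-{[(4-methoxybenzyl)oxy]methyl}-4,6,6-trimethylcyclohex-3-en-1-one, via sodium nitronate 15 (not isolated)
Conditions: NaOMe (1.1 equiv), MeOH, 0 °C; then added to TiCl3 (4 equiv, aq), NH4OAc buffer (pH 5–6), MeOH/H2O, 0 °C → rt
Reagents that add atoms: water, O
Why: reductive Nef reaction: TiCl3 (trivalent titanium) takes the preformed nitronate down to the carbonyl oxidation level and water releases the C5 ketone, while the buffered, weakly acidic medium should keep the β,γ-alkene out of conjugation and the PMB ether intact.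

Step 10
Reactants: 16 (5R)-5-{[(4-methoxybenzyl)oxy]methyl}-4,6,6-trimethylcyclohex-3-en-1-one
Product: 17 (1R,5R)-5-{[(4-methoxybenzyl)oxy]methyl}-4,6,6-trimethylcyclohex-3-en-1-ol (hydroxyl trans to CH2OPMB)
Conditions: (3aS)-1-methyl-3,3-diphenyltetrahydro-1H,3H-pyrrolo[1,2-c][1,3,2]oxazaborole ((S)-Me-CBS, 20 mol %), BH3·SMe2 (0.8 equiv, slow addition), THF, −20 °C; MeOH
Reagents that add atoms: none
Why: Corey–Bakshi–Shibata reduction under reagent control: the carbonyl should bind the oxazaborolidine boron through the lone pair on the C4H2 side, away from quaternary C6, so that the N-bound borane delivers hydride to the face giving the (R)-carbinol at C5, trans to the C1 side chain, whatever the ring's own bias; a ketone of (S) configuration at the side-chain carbon would give the separable cis diastereomer, so the step should also raise enantiomeric purity.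

Step 11
Reactants: 17 (1R,5R)-5-{[(4-methoxybenzyl)oxy]methyl}-4,6,6-trimethylcyclohex-3-en-1-ol
Product: 18 (1R,5R)-5-{[(4-methoxybenzyl)oxy]methyl}-4,6,6-trimethylcyclohex-3-en-1-yl acetate
Conditions: Ac2O (3 equiv), Et3N (4 equiv), 4-(dimethylamino)pyridine (10 mol %), CH2Cl2, rt
Reagents that add atoms: acetic anhydride, CC(=O)OC(C)=O
Why: DMAP-catalysed acetylation of the hindered secondary alcohol, with retention at C5 because only the O–H bond is broken.

Step 12
Reactants: 18 (1R,5R)-5-{[(4-methoxybenzyl)oxy]methyl}-4,6,6-trimethylcyclohex-3-en-1-yl acetate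
Product: 19 (1R,5R)-5-(hydroxymethyl)-4,6,6-trimethylcyclohex-3-en-1-yl acetate
Conditions: DDQ (1.3 equiv), CH2Cl2/pH 7 phosphate buffer (10:1), 0 °C → rt
Reagents that add atoms: none
Why: oxidative PMB ether cleavage by DDQ (hydride abstraction at the electron-rich benzylic position, then hydrolysis) at neutral pH, which should spare the acetate and the trisubstituted alkene.

Step 13
Reactants: 19 (1R,5R)-5-(hydroxymethyl)-4,6,6-trimethylcyclohex-3-en-1-yl acetate; 20 umbelliferone (7-hydroxy-2H-chromen-2-one)
Product: 21 (1R,5R)-4,6,6-trimethyl-5-{[(2-oxo-2H-chromen-7-yl)oxy]methyl}cyclohex-3-en-1-yl acetate (target)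
Conditions: PPh3 (1.5 equiv), DIAD (1.5 equiv), 20 (1.3 equiv), THF, 0 °C → rt
Reagents that add atoms: none
Why: Mitsunobu etherification, in which the primary alcohol is activated as its oxyphosphonium salt and displaced by the acidic 7-hydroxyl of umbelliferone; no stereocentre is involved and the acetate is inert.

Compound list
1 | propane-1,3-diol | OCCCO | starting material
2 | sodium 3-hydroxypropan-1-olate | [Na+].[O-]CCCO | intermediate (not isolated)
3 | 3-[(4-methoxybenzyl)oxy]propan-1-ol | OCCCOCc1ccc(OC)cc1 | intermediate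
4 | 3-[(4-methoxybenzyl)oxy]propanal | O=CCCOCc1ccc(OC)cc1 | intermediate
5 | vinylmagnesium bromide | C=C[Mg]Br | starting material
6 | 5-[(4-methoxybenzyl)oxy]pent-1-en-3-ol (racemic) | C=CC(O)CCOCc1ccc(OC)cc1 | intermediate
7 | 5-[(4-methoxybenzyl)oxy]pent-1-en-3-one | C=CC(=O)CCOCc1ccc(OC)cc1 | intermediate
8 | (Z)-3-(triethylsilyloxy)-5-(4-methoxybenzyloxy)penta-1,3-diene | C=C/C(O[Si](CC)(CC)CC)=C/COCc1ccc(OC)cc1 | intermediate
9 | 2-methyl-1-nitroprop-1-ene | CC(C)=C[N+](=O)[O-] | starting material
10 | triethyl{[(4S,6R)-6-{[(4-methoxybenzyl)oxy]methyl}-5,5-dimethyl-4-nitrocyclohex-1-en-1-yl]oxy}silane (nitro cis to CH2OPMB) | O=[N+]([O-])[C@H]1CC=C(O[Si](CC)(CC)CC)[C@@H](COCc2ccc(OC)cc2)C1(C)C | intermediate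
11 | lithium nitronate of 10 (C=NO2Li at the former nitro carbon, enol silane intact, (R) at the CH2OPMB carbon) | [Li+].[O-][N+]([O-])=C1CC=C(O[Si](CC)(CC)CC)[C@@H](COCc2ccc(OC)cc2)C1(C)C | intermediate (not isolated)
12 | dilithium nitronate enolate (nitronate at C5, lithium enolate O–C2=C3, (R) at C1) | [Li+].[Li+].[O-][N+]([O-])=C1CC=C([O-])[C@@H](COCc2ccc(OC)cc2)C1(C)C | intermediate (not isolated)
13 | (6R)-6-{[(4-methoxybenzyl)oxy]methyl}-5,5-dimethyl-4-nitrocyclohex-1-en-1-yl trifluoromethanesulfonate (C4 epimers) | O=[N+]([O-])C1CC=C(OS(=O)(=O)C(F)(F)F)[C@@H](COCc2ccc(OC)cc2)C1(C)C | intermediate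
14 | 1-methoxy-4-({[(1R)-2,6,6-trimethyl-5-nitrocyclohex-2-en-1-yl]methoxy}methyl)benzene (C5 epimers) | O=[N+]([O-])C1CC=C(C)[C@@H](COCc2ccc(OC)cc2)C1(C)C | intermediate
15 | sodium nitronate of 14 | [Na+].[O-][N+]([O-])=C1CC=C(C)[C@@H](COCc2ccc(OC)cc2)C1(C)C | intermediate (not isolated)
16 | (5R)-5-{[(4-methoxybenzyl)oxy]methyl}-4,6,6-trimethylcyclohex-3-en-1-one | O=C1CC=C(C)[C@@H](COCc2ccc(OC)cc2)C1(C)C | intermediate
17 | (1R,5R)-5-{[(4-methoxybenzyl)oxy]methyl}-4,6,6-trimethylcyclohex-3-en-1-ol | O[C@@H]1CC=C(C)[C@@H](COCc2ccc(OC)cc2)C1(C)C | intermediate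
18 | (1R,5R)-5-{[(4-methoxybenzyl)oxy]methyl}-4,6,6-trimethylcyclohex-3-en-1-yl acetate | CC(=O)O[C@@H]1CC=C(C)[C@@H](COCc2ccc(OC)cc2)C1(C)C | intermediate
19 | (1R,5R)-5-(hydroxymethyl)-4,6,6-trimethylcyclohex-3-en-1-yl acetate | CC(=O)O[C@@H]1CC=C(C)[C@@H](CO)C1(C)C | intermediate
20 | umbelliferone (7-hydroxy-2H-chromen-2-one) | O=c1ccc2ccc(O)cc2o1 | starting material
21 | (1R,5R)-4,6,6-trimethyl-5-{[(2-oxo-2H-chromen-7-yl)oxy]methyl}cyclohex-3-en-1-yl acetate | CC(=O)O[C@@H]1CC=C(C)[C@@H](COc2ccc3ccc(=O)oc3c2)C1(C)C | target

Total step count: 13. Longest linear sequence: 13 steps (1 → 21); 5, 9 and 20 are bought.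

Steps most likely to fail

Step 6 (carries the label). The hindered β,β-dimethyl terminus may react too slowly under hydrogen-bond catalysis, facial discrimination at C1 may be weak, or silyl transfer to the nitronate may interrupt ring closure. The fallback uses known chemistry and sets out from 8 and 9. The uncatalysed thermal cycloaddition (toluene, 100 °C, sealed tube, BHT; 10 kbar if needed) should give the racemic cycloadduct F1. The conditions of steps 7 to 9 should then give the racemic enol triflate F2, the racemic methylated nitro compound F3 and the racemic ketone F4. The reduction of step 10 then serves as the resolution: (S)-Me-CBS should form the (R)-carbinol from both enantiomers, giving 17 from the (R)-ketone and the cis alcohol F5 from the (S)-ketone, which are separated by chromatography. The route is rejoined at 17, at the cost of half the material.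

Step 7. Proton transfer to the enolate, or sulfonylation of the nitronate oxygen, may compete with O-triflation of the enolate. The fallback removes the nitro group before any enolate is made and sets out from 10. Base-mediated aerobic Nef oxidation (DBU, O2, MeCN, rt) should give the keto enol silane F6. Corey–Bakshi–Shibata reduction with (S)-Me-CBS and catecholborane (toluene, −78 °C, a hydride source that spares the enol silane) should give the hydroxy enol silane F7. MeLi (2.1 equiv) followed by PhNTf2 should then triflate the enolate in preference to the hindered lithium alkoxide and give the hydroxy enol triflate F8. Stille methylation under the conditions of step 8 returns to the route at 17.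

Step 10. Hydride has to enter syn to the C1 side chain, so reagent control may be mismatched with the ring's own facial bias and the trans selectivity may erode; hydroboration of the ring alkene may also compete. The fallback replaces reagent control by intramolecular delivery and sets out from 16. DDQ (CH2Cl2/pH 7 buffer) should give the hydroxy ketone F9. Saksena–Evans reduction with Me4NBH(OAc)3 (MeCN/AcOH, −20 °C) should pass hydride from the C1′ alkoxyborohydride to the carbonyl face it overhangs and give the trans diol F10. Mitsunobu reaction with 20 should take place at the primary hydroxyl only, since the hindered secondary hydroxyl is inert and the trans diol cannot close a bridged ether, giving the hydroxy ether F11. Acetylation (Ac2O, Et3N, 4-(dimethylamino)pyridine) returns to the route at 21.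

Further compounds
F1 | step 6 | racemic triethyl{[6-{[(4-methoxybenzyl)oxy]methyl}-5,5-dimethyl-4-nitrocyclohex-1-en-1-yl]oxy}silane | O=[N+]([O-])C1CC=C(O[Si](CC)(CC)CC)C(COCc2ccc(OC)cc2)C1(C)C
F2 | step 6 | racemic 6-{[(4-methoxybenzyl)oxy]methyl}-5,5-dimethyl-4-nitrocyclohex-1-en-1-yl trifluoromethanesulfonate | O=[N+]([O-])C1CC=C(OS(=O)(=O)C(F)(F)F)C(COCc2ccc(OC)cc2)C1(C)C
F3 | step 6 | racemic 1-methoxy-4-{[(2,6,6-trimethyl-5-nitrocyclohex-2-en-1-yl)methoxy]methyl}benzene | O=[N+]([O-])C1CC=C(C)C(COCc2ccc(OC)cc2)C1(C)C
F4 | step 6 | racemic 5-{[(4-methoxybenzyl)oxy]methyl}-4,6,6-trimethylcyclohex-3-en-1-one | O=C1CC=C(C)C(COCc2ccc(OC)cc2)C1(C)C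
F5 | step 6 | (1R,5S)-5-{[(4-methoxybenzyl)oxy]methyl}-4,6,6-trimethylcyclohex-3-en-1-ol (hydroxyl cis to CH2OPMB) | O[C@@H]1CC=C(C)[C@H](COCc2ccc(OC)cc2)C1(C)C
F6 | step 7 | (5R)-5-{[(4-methoxybenzyl)oxy]methyl}-6,6-dimethyl-4-[(triethylsilyl)oxy]cyclohex-3-en-1-one | O=C1CC=C(O[Si](CC)(CC)CC)[C@@H](COCc2ccc(OC)cc2)C1(C)C
F7 | step 7 | (1R,5R)-5-{[(4-methoxybenzyl)oxy]methyl}-6,6-dimethyl-4-[(triethylsilyl)oxy]cyclohex-3-en-1-ol | O[C@@H]1CC=C(O[Si](CC)(CC)CC)[C@@H](COCc2ccc(OC)cc2)C1(C)C
F8 | step 7 | (4R,6R)-4-hydroxy-6-{[(4-methoxybenzyl)oxy]methyl}-5,5-dimethylcyclohex-1-en-1-yl trifluoromethanesulfonate | O[C@@H]1CC=C(OS(=O)(=O)C(F)(F)F)[C@@H](COCc2ccc(OC)cc2)C1(C)C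
F9 | step 10 | (5R)-5-(hydroxymethyl)-4,6,6-trimethylcyclohex-3-en-1-one | O=C1CC=C(C)[C@@H](CO)C1(C)C
F10 | step 10 | (1R,5R)-5-(hydroxymethyl)-4,6,6-trimethylcyclohex-3-en-1-ol | O[C@@H]1CC=C(C)[C@@H](CO)C1(C)C
F11 | step 10 | 7-{[(1R,5R)-5-hydroxy-2,6,6-trimethylcyclohex-2-en-1-yl]methoxy}-2H-chromen-2-one | O[C@@H]1CC=C(C)[C@@H](COc2ccc3ccc(=O)oc3c2)C1(C)C
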